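The first reading of the midnight flask, at 10.0 s, shows 3.0 % target, and from that moment I run the flask in slow motion.

in all of them: substrate 20 mM

| charge | precatalyst | remark |
|---|---|---|
| midnight | 12 µM | the very flask that is asked about, followed so far |
| winter | 18 µM | run made earlier |
| flask | 12 µM |  |

midnight run (percent of the substrate charged)

| time / s | target / % |
|---|---|
| 10.0 | 3.0 |
| 15.0 | 5.6 |
| 30.0 | 13.2 |
| 50.0 | 20.2 |
| 60.0 | 24.7 |
| 80.0 | 27.7 |
| 120 | 34.4 |

winter run (percent of the substrate charged)

| time / min | target / % |
|---|---|
| 0.200 | 6.0 |
| 0.333 | 11.2 |
| 0.417 | 13.9 |
| 0.667 | 19.6 |
| 1.00 | 27.8 |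
| 1.50 | 37.6 |
| 2.50 | 49.1 |

(each reading ± 1 percentage point)

1. factor on the rate of making target when 30 % of the substrate are converted if precatalyst is charged twice over
2. factor on the rate when 30 % of the substrate are converted if precatalyst is charged at 60 µM instead

In the first instants the midnight flask starts from precatalyst as charged, and target has to wait for enzyme to appear. For the middle I take the enzyme level as flat, and conversion as running on a clock whose speed goes with the charge. Dividing one run's rate by the other's at equal conversion removes time: at the same substrate charge, I take the time to a conversion, less a fixed delay, to go inversely with the charge. Midnight reaches 27.7 % at 80.0 s, and winter reaches 27.8 % at 1.00 min: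

delay = (winter charge × winter time − midnight charge × midnight time) / (winter charge − midnight charge) = 20.0 s

This lag, the time by which the enzyme's clock stands behind the wall clock (the induction period), is a rough reading, given a scatter of 1 percentage point. The pair near 20.2 % reads 20.1 s.

Towards the end of the readings, midnight passes 30 % at about 93.7 s, by interpolation. On my clock another charge gets there at the time given below, and I take enzyme then to be at a share one minus exp(−time/lag) of its final level. At equal conversion substrate and target are equal, so I reckon the rate factor as charge factor × ratio of shares:

doubled: at 56.9 s, factor 1.90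

60 µM: at 34.7 s, factor 4.16

The forecast says 1.47 (1.3 to 1.7) and 2.45 (2 to 3.2), on the ground of “a precatalyst that splits into two active units”. My reckoning differs: one enzyme per precatalyst, plus the lag.

The flask gives 1.91 and 4.00.

    precatalyst ⇌ enzyme (K = 0.876, k = 0.0259 s⁻¹)
    substrate + enzyme → target + enzyme, rate k2*[substrate]*[enzyme]/(1 + ([substrate]/Km2) + ([target]/Kp2)) (40.8 mM, 0.692 mM, k = 5390 M⁻¹ s⁻¹)

At 0.600 min the lag puts the flask's enzyme at 0.835 of its final level, and the flask stands at 0.864. For the doubled flask, the lag and the 1.48 min of this flask give a time factor of 0.613, and that run gives 0.591. At 6.00 min the flask holds 46.7 % of the catalyst charged as enzyme and 53.3 % as precatalyst. The rate at 30 % conversion is held down by the falling back of enzyme to precatalyst: the run without that step has 1.75 times the actual rate there.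

(All runs are calculated with constants of no real substance; the scatter is artificial.)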